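**Retrosynthetic overview**
Target ⇒ acetate and C14 methylene last ⇒ δ-lactone (C9–O–C15–C14–C13–C8) by C13–C14 alkylation from a C9 bromoacetate ⇒ cyclopentene (C8, C9, C11, C12, C13) by ring-closing metathesis ⇒ C9–O by a singlet-oxygen ene reaction ⇒ C8–C13 by Ireland–Claisen rearrangement ⇒ alkenyl triflate 15.
15 ⇒ ring B (C5–C10) by C7–C8 enolate alkylation ⇒ adduct 10 ⇒ Diels–Alder reaction of 2-silyloxydiene 3 (C1–C4) with 3-propanoyl butenolide 9 (alkene C10=C5), made from (R)-lactone 4, whose carbinol carbon becomes C6 and steers all later stereocentres.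
Enabling feature: ring A (C1–C5, C10) is trans-fused to ring B but cis-fused to the five-membered lactone ring (C10, C19, O, C6, C5). C10=C5 can therefore be the alkene of a butenolide before ring B exists: it is not a bridgehead alkene, its C6 substituent blocks one face, and the C9 ketone needed later is the second activating group.
Ring order: γ-lactone (purchased) → ring A (step 6) → ring B (step 7) → cyclopentene (step 15) → δ-lactone (step 17).

Key step: step 6

Numbering used in the names: ring A = C1–C5 + C10; ring B = C5–C10; C19 = lactone carbonyl on C10 (oxygen on C6); cyclopentene = C8, C9, C11, C12, C13; δ-lactone = C9–O–C15(=O)–C14–C13–C8; β = the face of ring B that carries the C19–O bridge, α = the opposite face.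
Assumption: (R)-lactone 4 is bought as the single enantiomer; C11 in 16–19, the ethylidene geometry in 20–22 and C13 in 20–26 are mixtures that converge in steps 13, 14 and 17.

**Step 1**
Reactants: 1 N-methoxy-N-methylisobutyramide
Product: 2 4-methylpent-1-en-3-one
Conditions: CH2=CHMgBr, THF, 0 °C; cold 1 M HCl quench
Reagents that add atoms: vinylmagnesium bromide, C=C[Mg]Br
Why: Weinreb ketone synthesis, in which the chelated tetrahedral adduct survives until the acidic quench, so the Grignard reagent adds once and the liberated amine is protonated before it can add to the enone.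

**Step 2**
Reactants: 2 4-methylpent-1-en-3-one
Product: 3 tert-butyldimethyl[(4-methylpenta-1,3-dien-3-yl)oxy]silane
Conditions: TBSOTf, Et3N, Et2O, 0 °C
Reagents that add atoms: tert-butyldimethylsilyl triflate, CC(C)(C)[Si](C)(C)OS(=O)(=O)C(F)(F)F
Why: Soft enolisation (silyl triflate and amine): the isopropyl C–H is the only α-hydrogen, so a single cross-conjugated 2-silyloxydiene should form.

**Step 3**
Reactants: 4 (R)-5-(hydroxymethyl)dihydrofuran-2(3H)-one
Product: 5 (R)-5-(bromomethyl)dihydrofuran-2(3H)-one
Conditions: CBr4, PPh3, CH2Cl2, 0 → 23 °C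
Reagents that add atoms: carbon tetrabromide, BrC(Br)(Br)Br
Why: Appel reaction at the primary carbon, which leaves the stereocentre (the later C6) untouched.

**Step 4**
Reactants: 5 (R)-5-(bromomethyl)dihydrofuran-2(3H)-one
Product: 6 (5R)-5-(bromomethyl)-3-propanoyldihydrofuran-2(3H)-one (C3 epimers)
Conditions: LiN(i-Pr)2 (LDA), THF, −78 °C; EtC(O)N(OMe)Me; aq NH4Cl
Reagents that add atoms: N-methoxy-N-methylpropanamide, CCC(=O)N(C)OC
Why: Crossed Claisen-type C-acylation of the lactone lithium enolate by a Weinreb amide, whose chelated adduct collapses only on work-up; the new α-centre is an epimer mixture that is removed in step 6.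

**Step 5**
Reactants: 6 (5R)-5-(bromomethyl)-3-propanoyldihydrofuran-2(3H)-one (C3 epimers)
Product: 7 (5R)-5-(bromomethyl)-3-(phenylselanyl)-3-propanoyldihydrofuran-2(3H)-one (C3 epimers)
Conditions: PhSeCl, pyridine, CH2Cl2, 0 °C
Reagents that add atoms: benzeneselenenyl chloride, Cl[Se]c1ccccc1
Why: α-Selenenylation of the enol of the β-keto lactone; the quaternary selenide centre is removed in step 6.

**Step 6**
Reactants: 7 (5R)-5-(bromomethyl)-3-(phenylselanyl)-3-propanoyldihydrofuran-2(3H)-one (C3 epimers); 3 tert-butyldimethyl[(4-methylpenta-1,3-dien-3-yl)oxy]silane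
Product: 10 Diels–Alder adduct (ring A cis-fused to the γ-lactone; C10 propanoyl, C5–H and C6 bromomethyl on one lactone face; C2=C3 TBS enol ether), via selenoxide 8 (not isolated), via acyl butenolide 9 (not isolated)
Conditions: H2O2 (30 %), CH2Cl2, 0 °C; cold NaHCO3 wash; then 3, ZnCl2 (10 mol %), CH2Cl2, −78 → 0 °C
Reagents that add atoms: none
Why: Oxidation of 7 gives selenoxide 8, whose syn-elimination toward the ring CH2 releases acyl butenolide 9 with C10=C5 activated by the lactone and the ketone carbonyl; 9 and diene 3 then combine in a normal-demand Diels–Alder reaction that is strongly asynchronous (C4–C5 bonding leads, as in a Mukaiyama–Michael addition, and C1–C10 follows), which lets the 4,4-dimethyl terminus react although its s-cis form is strained. The closest known type is the Diels–Alder reaction of 2-silyloxydienes with 2-acyl cycloalkenones and with 5-substituted butenolides. Ring A is closed by the [4+2] cycloaddition itself (six-membered, suprafacial on both partners), while the γ-lactone ring is carried in. C5 and C10 are controlled by C6: the diene adds to the butenolide face anti to the bromomethyl group, which gives the cis ring A/lactone fusion and places the propanoyl group cis to CH2Br, and no endo/exo issue arises because each diene terminus carries two identical substituents. The required regioselectivity (C4 to C5, C1 to C10) is secured electronically (C4 is the nucleophilic enol ether β-carbon, C5 the doubly activated β-carbon) and sterically (the CH2 terminus meets the carbon that becomes quaternary). Reaction through the oxadiene of 9 and γ-enolisation of 9 are held back by generating 9 cold and base-free and by the hindered tetrasubstituted enol ether bond of 3.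

**Step 7**
Reactants: 10 Diels–Alder adduct (ring A cis-fused to the γ-lactone; C10 propanoyl, C5–H and C6 bromomethyl on one lactone face; C2=C3 TBS enol ether)
Product: 11 tricyclic keto lactone (rings A and B plus the C19–O–C6 bridge; C9 ketone; C8 methyl epimers; C2=C3 TBS enol ether)
Conditions: NaN(SiMe3)2, THF, −78 → 0 °C
Reagents that add atoms: none
Why: Intramolecular enolate C-alkylation (six-membered, exo-tet): only C8 can enolise because C10 is quaternary, and the cis propanoyl and bromomethyl groups close ring B as a bicyclo[3.2.1] lactone, which makes rings A and B trans-fused; the C8 epimer mixture is erased in step 8.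

**Step 8**
Reactants: 11 tricyclic keto lactone (rings A and B plus the C19–O–C6 bridge; C9 ketone; C8 methyl epimers; C2=C3 TBS enol ether)
Product: 13 C3-keto alkenyl triflate (C8=C9; triflate on C9), via enol triflate 12 (not isolated)
Conditions: KN(SiMe3)2, PhNTf2, THF, −78 → 0 °C; then 1 M HCl, THF, 23 °C
Reagents that add atoms: N-phenylbis(trifluoromethanesulfonimide), O=S(=O)(N(c1ccccc1)S(=O)(=O)C(F)(F)F)C(F)(F)F
Why: O-triflation of the only possible ketone enolate (toward C8), then acid hydrolysis of the ring A silyl enol ether to the C3 ketone; no stereocentre is formed.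

**Step 9**
Reactants: 13 C3-keto alkenyl triflate (C8=C9; triflate on C9)
Product: 14 3α-hydroxy alkenyl triflate
Conditions: LiBH(s-Bu)3 (L-Selectride), THF, −78 °C
Reagents that add atoms: none
Why: Ketone reduction by a bulky trialkylborohydride: equatorial hydride delivery to the 4,4-dimethyl-3-ketone of the trans-fused rings A and B should give the axial 3α-alcohol, while the hindered lactone and the alkenyl triflate are not touched at −78 °C.

**Step 10**
Reactants: 14 3α-hydroxy alkenyl triflate
Product: 15 3α-TBS-oxy alkenyl triflate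
Conditions: TBSOTf, 2,6-lutidine, CH2Cl2, 0 °C
Reagents that add atoms: tert-butyldimethylsilyl triflate, CC(C)(C)[Si](C)(C)OS(=O)(=O)C(F)(F)F
Why: Silyl ether formation with the reactive silyl triflate, needed because the later steps use strong bases and an acylation of another hydroxyl group.

**Step 11**
Reactants: 15 3α-TBS-oxy alkenyl triflate
Product: 16 C11 allylic alcohol (1-hydroxyethyl on C9 of the C8=C9 alkene; C11 epimers)
Conditions: MeCHO, CrCl2, NiCl2 (cat.), DMF, 23 °C
Reagents that add atoms: acetaldehyde, CC=O
Why: Nozaki–Hiyama–Kishi coupling: nickel inserts into the alkenyl triflate and the alkenylchromium species formed by transmetalation adds only to the aldehyde, so lactone and silyl ether survive; the new C11 centre is an epimer mixture that disappears in step 13.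

**Step 12**
Reactants: 16 C11 allylic alcohol (1-hydroxyethyl on C9 of the C8=C9 alkene; C11 epimers); 17 3-methylbut-3-enoic acid
Product: 18 allylic 3-methylbut-3-enoate
Conditions: DCC, DMAP (cat.), CH2Cl2, 0 °C
Reagents that add atoms: none
Why: Steglich esterification at low temperature with little DMAP, to keep the β,γ-double bond of the acid out of conjugation.

**Step 13**
Reactants: 18 allylic 3-methylbut-3-enoate
Product: 22 methyl ester (8β-methyl; 8α-CH(CO2Me)(isopropenyl); C9 ethylidene), via silyl ketene acetal 19 (not isolated), via trimethylsilyl ester 20 (not isolated), via carboxylic acid 21 (not isolated)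
Conditions: LiN(i-Pr)2 (LDA), TMSCl, THF, −78 → 65 °C; 1 M HCl; then CH2N2, Et2O, 0 °C
Reagents that add atoms: diazomethane, C=[N+]=[N-]
Why: Ireland–Claisen rearrangement: the ester enolate is trapped as silyl ketene acetal 19, whose [3,3] shift delivers C13 suprafacially to C8 on the α face (away from the lactone bridge), which sets quaternary C8 (methyl β), moves the double bond to C9=C11 and leaves the carboxyl group on C13, then esterified with diazomethane.

**Step 14**
Reactants: 22 methyl ester (8β-methyl; 8α-CH(CO2Me)(isopropenyl); C9 ethylidene)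
Product: 24 9α-hydroxy-9β-vinyl ester, via allylic hydroperoxide 23 (not isolated)
Conditions: O2, hν, tetraphenylporphyrin (cat.), CH2Cl2, 0 °C; then PPh3
Reagents that add atoms: dioxygen, O=O
Why: Schenck ene reaction of singlet oxygen: the ethylidene methyl group offers the only allylic hydrogens of the trisubstituted alkene (C8 and C10 are quaternary), so oxygen can only bond to C9 with the double bond moving to C11=CH2, attack from the α face (away from the β-axial C8 methyl group and the lactone bridge) sets the C9 carbinol, and PPh3 reduces the hydroperoxide under neutral conditions that avoid lactonisation onto the C13 ester, while the less electron-rich isopropenyl group should react far more slowly.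

**Step 15**
Reactants: 24 9α-hydroxy-9β-vinyl ester
Product: 25 cyclopentenol (C11=C12 ring closed; 9α-OH; C13–H epimers)
Conditions: second-generation Hoveyda–Grubbs catalyst (5 mol %), toluene, 80 °C
Reagents that add atoms: none
Why: Ring-closing metathesis between the C9 vinyl and the C13 isopropenyl group gives the trisubstituted C11=C12 cyclopentene with loss of ethylene; no stereocentre is formed.

**Step 16**
Reactants: 25 cyclopentenol (C11=C12 ring closed; 9α-OH; C13–H epimers)
Product: 26 9α-bromoacetate
Conditions: BrCH2COBr, pyridine, DMAP (cat.), CH2Cl2, 0 → 23 °C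
Reagents that add atoms: bromoacetyl bromide, BrCC(Br)=O
Why: O-acylation of the tertiary allylic alcohol by a highly reactive acyl bromide (acylpyridinium or bromoketene pathway).

**Step 17**
Reactants: 26 9α-bromoacetate
Product: 27 pentacyclic bis-lactone (δ-lactone closed; C14 H2; 3α-OTBS)
Conditions: KN(SiMe3)2, THF, −78 → 0 °C
Reagents that add atoms: none
Why: Intramolecular enolate C-alkylation (six-membered, exo-tet): the C13 ester dienolate attacks the bromoacetate carbon through its α-position, and because the tether hangs from the C9 oxygen it can reach C13 only on that face, so the quaternary C13 centre is forced, the C13 epimers converge and the C11=C12 bond stays in place.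

**Step 18**
Reactants: 27 pentacyclic bis-lactone (δ-lactone closed; C14 H2; 3α-OTBS)
Product: 28 C14 dimethylaminomethyl lactone (C14 epimers)
Conditions: LiN(i-Pr)2 (LDA), THF, −78 °C; CH2=NMe2+ I−, −78 → 23 °C
Reagents that add atoms: N,N-dimethylmethyleneiminium iodide (Eschenmoser's salt), C=[N+](C)C.[I-]
Why: Mannich reaction of the lithium enolate of the δ-lactone, C14 being the only enolisable carbon; the C14 centre is removed in step 19.

**Step 19**
Reactants: 28 C14 dimethylaminomethyl lactone (C14 epimers)
Product: 30 O-TBS 3-deacetyl derivative of the target (α-methylene lactone), via ammonium iodide 29 (not isolated)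
Conditions: MeI, CH2Cl2/MeOH, 23 °C; then aq NaHCO3, 23 °C
Reagents that add atoms: none
Why: N-methylation followed by base-induced β-elimination of trimethylamine (Hofmann-type) gives the α-methylene lactone.

**Step 20**
Reactants: 30 O-TBS 3-deacetyl derivative of the target (α-methylene lactone)
Product: 31 3-deacetyl derivative of the target (3α-alcohol)
Conditions: HF·pyridine, THF, 0 → 23 °C
Reagents that add atoms: none
Why: Desilylation by buffered HF, which spares the α-methylene lactone and the other ester groups.

**Step 21**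
Reactants: 31 3-deacetyl derivative of the target (3α-alcohol)
Product: 32 target
Conditions: Ac2O, DMAP, Et3N, CH2Cl2, 23 °C
Reagents that add atoms: acetic anhydride, CC(=O)OC(C)=O
Why: DMAP-catalysed acetylation of the axial 3α-alcohol, the only free hydroxyl group.

**Compound list**
1 | N-methoxy-N-methylisobutyramide | CC(C)C(=O)N(C)OC | starting material
2 | 4-methylpent-1-en-3-one | C=CC(=O)C(C)C | intermediate
3 | tert-butyldimethyl[(4-methylpenta-1,3-dien-3-yl)oxy]silane | C=CC(O[Si](C)(C)C(C)(C)C)=C(C)C | intermediate
4 | (R)-5-(hydroxymethyl)dihydrofuran-2(3H)-one | OC[C@H]1CCC(=O)O1 | starting material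
5 | (R)-5-(bromomethyl)dihydrofuran-2(3H)-one | BrC[C@H]1CCC(=O)O1 | intermediate
6 | (5R)-5-(bromomethyl)-3-propanoyldihydrofuran-2(3H)-one (C3 epimers) | CCC(=O)C1C[C@H](CBr)OC1=O | intermediate
7 | (5R)-5-(bromomethyl)-3-(phenylselanyl)-3-propanoyldihydrofuran-2(3H)-one (C3 epimers) | CCC(=O)C1([Se]c2ccccc2)C[C@H](CBr)OC1=O | intermediate
8 | selenoxide of 7 | CCC(=O)C1([Se](=O)c2ccccc2)C[C@H](CBr)OC1=O | intermediate
9 | acyl butenolide, (R)-5-(bromomethyl)-3-propanoylfuran-2(5H)-one | CCC(=O)C1=C[C@H](CBr)OC1=O | intermediate
10 | Diels–Alder adduct (ring A cis-fused to the γ-lactone; C10 propanoyl, C5–H and C6 bromomethyl on one lactone face; C2=C3 TBS enol ether) | CCC(=O)[C@]12CC=C(O[Si](C)(C)C(C)(C)C)C(C)(C)[C@H]1[C@H](CBr)OC2=O | intermediate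
11 | tricyclic keto lactone (rings A and B plus the C19–O–C6 bridge; C9 ketone; C8 methyl epimers; C2=C3 TBS enol ether) | CC1C[C@@H]2OC(=O)[C@@]3(C1=O)CC=C(O[Si](C)(C)C(C)(C)C)C(C)(C)[C@@H]23 | intermediate
12 | enol triflate (C8=C9) still carrying the ring A TBS enol ether | CC1=C(OS(=O)(=O)C(F)(F)F)[C@]23CC=C(O[Si](C)(C)C(C)(C)C)C(C)(C)[C@H]2[C@H](C1)OC3=O | intermediate
13 | C3-keto alkenyl triflate (C8=C9; triflate on C9) | CC1=C(OS(=O)(=O)C(F)(F)F)[C@]23CCC(=O)C(C)(C)[C@H]2[C@H](C1)OC3=O | intermediate
14 | 3α-hydroxy alkenyl triflate | CC1=C(OS(=O)(=O)C(F)(F)F)[C@]23CC[C@H](O)C(C)(C)[C@H]2[C@H](C1)OC3=O | intermediate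
15 | 3α-TBS-oxy alkenyl triflate | CC1=C(OS(=O)(=O)C(F)(F)F)[C@]23CC[C@H](O[Si](C)(C)C(C)(C)C)C(C)(C)[C@H]2[C@H](C1)OC3=O | intermediate
16 | C11 allylic alcohol (1-hydroxyethyl on C9 of the C8=C9 alkene; C11 epimers) | CC1=C(C(C)O)[C@]23CC[C@H](O[Si](C)(C)C(C)(C)C)C(C)(C)[C@H]2[C@H](C1)OC3=O | intermediate
17 | 3-methylbut-3-enoic acid | C=C(C)CC(=O)O | starting material
18 | allylic 3-methylbut-3-enoate | CC1=C(C(C)OC(=O)CC(C)=C)[C@]23CC[C@H](O[Si](C)(C)C(C)(C)C)C(C)(C)[C@H]2[C@H](C1)OC3=O | intermediate
19 | silyl ketene acetal of 18 | CC1=C(C(C)OC(O[Si](C)(C)C)=CC(C)=C)[C@]23CC[C@H](O[Si](C)(C)C(C)(C)C)C(C)(C)[C@H]2[C@H](C1)OC3=O | intermediate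
20 | trimethylsilyl ester after the [3,3] shift | CC=C1[C@@](C)(C(C(=O)O[Si](C)(C)C)C(C)=C)C[C@@H]2OC(=O)[C@]13CC[C@H](O[Si](C)(C)C(C)(C)C)C(C)(C)[C@@H]23 | intermediate
21 | carboxylic acid (acid on C13) | CC=C1[C@@](C)(C(C(=O)O)C(C)=C)C[C@@H]2OC(=O)[C@]13CC[C@H](O[Si](C)(C)C(C)(C)C)C(C)(C)[C@@H]23 | intermediate
22 | methyl ester (8β-methyl; 8α-CH(CO2Me)(isopropenyl); C9 ethylidene) | CC=C1[C@@](C)(C(C(=O)OC)C(C)=C)C[C@@H]2OC(=O)[C@]13CC[C@H](O[Si](C)(C)C(C)(C)C)C(C)(C)[C@@H]23 | intermediate
23 | allylic hydroperoxide (9α-OOH; 9β-vinyl) | C=C[C@]1(OO)[C@@](C)(C(C(=O)OC)C(C)=C)C[C@@H]2OC(=O)[C@]13CC[C@H](O[Si](C)(C)C(C)(C)C)C(C)(C)[C@@H]23 | intermediate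
24 | 9α-hydroxy-9β-vinyl ester | C=C[C@]1(O)[C@@](C)(C(C(=O)OC)C(C)=C)C[C@@H]2OC(=O)[C@]13CC[C@H](O[Si](C)(C)C(C)(C)C)C(C)(C)[C@@H]23 | intermediate
25 | cyclopentenol (C11=C12 ring closed; 9α-OH; C13–H epimers) | CC1=C[C@]2(O)[C@@](C)(C1C(=O)OC)C[C@@H]3OC(=O)[C@]24CC[C@H](O[Si](C)(C)C(C)(C)C)C(C)(C)[C@@H]34 | intermediate
26 | 9α-bromoacetate | CC1=C[C@]2(OC(=O)CBr)[C@@](C)(C1C(=O)OC)C[C@@H]3OC(=O)[C@]24CC[C@H](O[Si](C)(C)C(C)(C)C)C(C)(C)[C@@H]34 | intermediate
27 | pentacyclic bis-lactone (δ-lactone closed; C14 H2; 3α-OTBS) | C1C(=O)O[C@@]23C=C(C)[C@]1(C(=O)OC)[C@@]2(C)C[C@@H]1OC(=O)[C@]32CC[C@H](O[Si](C)(C)C(C)(C)C)C(C)(C)[C@@H]12 | intermediate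
28 | C14 dimethylaminomethyl lactone (C14 epimers) | CN(C)CC1C(=O)O[C@@]23C=C(C)[C@]1(C(=O)OC)[C@@]2(C)C[C@@H]1OC(=O)[C@]32CC[C@H](O[Si](C)(C)C(C)(C)C)C(C)(C)[C@@H]12 | intermediate
29 | ammonium iodide of 28 | C[N+](C)(C)CC1C(=O)O[C@@]23C=C(C)[C@]1(C(=O)OC)[C@@]2(C)C[C@@H]1OC(=O)[C@]32CC[C@H](O[Si](C)(C)C(C)(C)C)C(C)(C)[C@@H]12.[I-] | intermediate
30 | O-TBS 3-deacetyl derivative of the target (α-methylene lactone) | C=C1C(=O)O[C@@]23C=C(C)[C@]1(C(=O)OC)[C@@]2(C)C[C@@H]1OC(=O)[C@]32CC[C@H](O[Si](C)(C)C(C)(C)C)C(C)(C)[C@@H]12 | intermediate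
31 | 3-deacetyl derivative of the target (3α-alcohol) | C=C1C(=O)O[C@@]23C=C(C)[C@]1(C(=O)OC)[C@@]2(C)C[C@@H]1OC(=O)[C@]32CC[C@H](O)C(C)(C)[C@@H]12 | intermediate
32 | target | C=C1C(=O)O[C@@]23C=C(C)[C@]1(C(=O)OC)[C@@]2(C)C[C@@H]1OC(=O)[C@]32CC[C@H](OC(C)=O)C(C)(C)[C@@H]12 | target

**Step count**
Total: 21 steps. Longest linear sequence: 19 steps (steps 3–21, from lactone 4). The diene branch (steps 1–2) joins in step 6 and acid 17 joins in step 12.

**Steps most likely to fail**

Step 6. The gem-dimethyl terminus of diene 3 may bond too slowly, so that butenolide 9 is lost to γ-enolisation (erosion of the C6 configuration), to dimerisation or to reaction through its oxadiene. The fallback is an anionic double Michael annulation and sets out from selenide 7 and enone 2. Butenolide 9 is generated as in step 6 and added at −78 °C to the cross-conjugated lithium dienolate of 2 (LDA, THF). The tertiary enolate carbon adds to C5 anti to the bromomethyl group, and the resulting C10 keto-lactone enolate closes onto the vinyl ketone to give the diketone adduct F1 (the C3 ketone analogue of 10). F1 is then treated with NaN(SiMe3)2 (2.1 equiv) followed by TBSOTf: the propanoyl enolate closes ring B as in step 7 while the C3 enolate is trapped as its TBS enol ether, and the route is rejoined at 11.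

Step 13. The [3,3] shift has to create quaternary C8 and an ethylidene between two quaternary carbons, so fragmentation of the silyl ketene acetal into a ketene and the allylic alkoxide may outrun it. The fallback moves a smaller unit and adds the alkene afterwards; it sets out from 16. A Johnson–Claisen rearrangement (MeC(OMe)3, cat. EtCO2H, xylene, 140 °C) should give, with the same α-face delivery, the C8 acetic ester F2. Palladium-catalysed α-alkenylation of its lithium enolate with 2-bromopropene (LiN(SiMe3)2; Pd(dba)2, P(t-Bu)3, toluene) then installs the isopropenyl group on C13, and the route is rejoined at 22.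

Step 16. Acylation of the tertiary C9 alcohol, which sits between two quaternary carbons, may be slower than ionisation of this allylic alcohol or loss of the acyl bromide as bromoketene oligomers. The fallback reverses the order of bond formation (C–C first, then lactonisation) and sets out from 25. With LDA (2.2 equiv, THF/DMPU, −78 °C) and methyl bromoacetate, the alkoxide–dienolate dianion should be C-alkylated at C13 on the ring face opposite the C8 methyl group, which is the face of the C9 oxygen, to give the hydroxy diester F3. On warming (or with catalytic NaOMe) the C9 alkoxide closes onto the new methyl ester, and the route is rejoined at 27.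

**Further compounds**
F1 | step 6 | diketone adduct (C3 ketone analogue of 10) | CCC(=O)[C@]12CCC(=O)C(C)(C)[C@H]1[C@H](CBr)OC2=O
F2 | step 13 | C8 acetic ester (8β-methyl; 8α-CH2CO2Me; C9 ethylidene) | CC=C1[C@@](C)(CC(=O)OC)C[C@@H]2OC(=O)[C@]13CC[C@H](O[Si](C)(C)C(C)(C)C)C(C)(C)[C@@H]23
F3 | step 16 | hydroxy diester (9α-OH; C13 bearing CO2Me and CH2CO2Me) | CC1=C[C@]2(O)[C@@](C)([C@@]1(CC(=O)OC)C(=O)OC)C[C@@H]3OC(=O)[C@]24CC[C@H](O[Si](C)(C)C(C)(C)C)C(C)(C)[C@@H]34
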